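**Retrosynthetic overview** (locants of the target decalin are used throughout: C1(H)Me–C2(H)O‑acyl–C3–C4–C4a(H)–C5(H)OH–C6(=O)–C7(=CMe2)–C8H2–C8a(Me); ring A = C1–C4/C4a/C8a, ring B = C4a–C8/C8a)
1. The side chain is built last on the C2 hydroxyl (acylation with a phosphonopropanoic acid, then Z‑selective olefination); the C6 ketone is unveiled in the final step by oxidation of the only allylic hydroxyl.
2. C1–H/C2–OH and C4a–H/C5–OH come from one double hydroboration of a C1=C2/C4a=C5 diene, both additions steered by the C8a methyl.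
3. Ring B and the C8–C8a bond come from an anionic oxy‑Cope rearrangement. The enabling feature is the chain C6(=O)–C7–C8–C8a–C1–C2: with C1–C2 written as an alkene (C1 carries only H/Me, C2 only the oxygen that hydroboration returns) it is a δ,ε‑unsaturated ketone; the enolate formed is trapped with acetone to bring in the isopropylidene carbons at C7.
4. The rearrangement substrate is a 2‑vinylbicyclo[2.2.2]oct‑5‑en‑2‑ol, made by a catalytic asymmetric Diels–Alder reaction of 2,3‑dimethylcyclohexa‑1,3‑diene with acrolein, deformylation and vinyl addition.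
5. Ring order: ring A (as the cyclohexadiene, from 2‑methylcyclohex‑2‑enone) → temporary bicyclo[2.2.2]octene → ring B in the key step.

Key step: step 6

Assumption: the iminium‑catalysed cycloaddition of step 3 is taken to follow the facial sense of the unsubstituted cyclohexa‑1,3‑diene/acrolein pair; the enantiomer of the imidazolidinone that gives 5 as drawn is fixed in a first screen.

**Route**

Step 1
Reactants: 1 2‑methylcyclohex‑2‑en‑1‑one
Product: 2 6‑methylcyclohexa‑1,5‑dien‑1‑yl trifluoromethanesulfonate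
Conditions: LiN(iPr)2 (LDA), THF, −78 °C; then PhNTf2, −78 → 0 °C
Reagents that add atoms: N‑phenylbis(trifluoromethanesulfonimide), O=S(=O)(N(c1ccccc1)S(=O)(=O)C(F)(F)F)C(F)(F)F
Why: Kinetic deprotonation of the enone at the α′‑methylene gives the cross‑conjugated lithium dienolate, whose O‑triflation (enol triflate formation) fixes the 2‑triflyloxy‑1,3‑diene without touching the existing C=C.

Step 2
Reactants: 2 6‑methylcyclohexa‑1,5‑dien‑1‑yl trifluoromethanesulfonate
Product: 3 2,3‑dimethylcyclohexa‑1,3‑diene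
Conditions: MeMgBr, Fe(acac)3 (5 mol %), THF/NMP, −30 → 0 °C; volatile product kept in solution
Reagents that add atoms: methylmagnesium bromide, C[Mg]Br
Why: Iron‑catalysed Kumada‑type cross‑coupling of an alkenyl triflate with MeMgBr is fast at low temperature and replaces the triflate by the second methyl, giving the symmetrical 2,3‑dimethyl diene.

Step 3
Reactants: 3 2,3‑dimethylcyclohexa‑1,3‑diene; 4 acrolein (prop‑2‑enal)
Product: 5 (1S,2R,4R)‑5,6‑dimethylbicyclo[2.2.2]oct‑5‑ene‑2‑carbaldehyde (endo)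
Conditions: 5‑benzyl‑2,2,3‑trimethylimidazolidin‑4‑one·HCl (10 mol %, the enantiomer that delivers (1S,2R,4R)‑5), MeCN/H2O 95:5, 0 °C → rt; exo isomer removed by chromatography
Reagents that add atoms: none
Why: Iminium‑catalysed Diels–Alder reaction in which the symmetrical diene leaves no regiochemical issue, the endo mode usual for cyclohexa‑1,3‑dienes places the formyl group syn to the new C=C, and the benzyl group of the catalyst shields one face of the acrolein iminium ion so that the three stereocentres of 5 are set by the catalyst; the minor exo adduct, which would lead to the antipodal ketone, is separated here.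

Step 4
Reactants: 5 (1S,2R,4R)‑5,6‑dimethylbicyclo[2.2.2]oct‑5‑ene‑2‑carbaldehyde
Product: 6 (1R,4R)‑5,6‑dimethylbicyclo[2.2.2]oct‑5‑en‑2‑one
Conditions: O2 (1 atm), Cu(OAc)2 (10 mol %), 2,2′‑bipyridine, DABCO, DMF, 40 °C
Reagents that add atoms: dioxygen, O=O
Why: Copper‑catalysed aerobic oxidative deformylation of an α‑branched aldehyde (oxygenation of the enol/enamine form and C–C cleavage of the α‑hydroperoxy aldehyde) removes the formyl carbon as formic acid and leaves the ketone, the two bridgehead stereocentres being untouched.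

Step 5
Reactants: 6 (1R,4R)‑5,6‑dimethylbicyclo[2.2.2]oct‑5‑en‑2‑one; 7 vinylmagnesium bromide
Product: 8 (1R,2R,4R)‑2‑ethenyl‑5,6‑dimethylbicyclo[2.2.2]oct‑5‑en‑2‑ol
Conditions: CeCl3 (anhydrous), THF, −78 °C; then H2O
Reagents that add atoms: none
Why: Grignard 1,2‑addition (organocerium variant to suppress enolisation) occurs from the carbonyl face flanked by the planar C=C bridge, less hindered than the face under the CH2–CH2 bridge, which sets the carbinol centre with the vinyl group syn to the ring alkene as the rearrangement requires.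

Step 6
Reactants: 8 (1R,2R,4R)‑2‑ethenyl‑5,6‑dimethylbicyclo[2.2.2]oct‑5‑en‑2‑ol; 9 acetone
Product: 13 (4aS,8aR)‑3‑(2‑hydroxypropan‑2‑yl)‑4a,5‑dimethyl‑3,4,4a,7,8,8a‑hexahydronaphthalen‑2(1H)‑one (C3 epimers), via potassium alkoxide 10 (not isolated), via potassium enolate 11 (not isolated), via chlorozinc enolate 12 (not isolated)
Conditions: KH (1.1 equiv), 18‑crown‑6, THF, 0 → 50 °C; then ZnCl2, −78 °C; then acetone, −78 → −20 °C; then H2O
Reagents that add atoms: none
Why: Deprotonation gives alkoxide 10, whose 1,5‑diene (vinyl C=C, carbinol carbon, bridgehead, ring C=C) undergoes a charge‑accelerated [3,3] shift through the boat geometry imposed by the cage, forming C8–C8a, cleaving the carbinol–bridgehead bond and releasing the bicyclo[2.2.2]octene strain as enolate 11; transmetalation to zinc and aldol addition to acetone then attach the three isopropylidene carbons at C7, the only enolate carbon. The closest known reaction type is the anionic oxy‑Cope rearrangement of 2‑vinylbicyclo[2.2.2]oct‑5‑en‑2‑ols to cis‑fused octalones, followed by a zinc‑enolate aldol addition. Ring B is closed by the sigmatropic shift itself: the ketone bridge and the vinyl group become the six‑membered ring B as the C8–C8a bond forms, while the ring that carried the diene becomes ring A with a C1=C2 double bond. The quaternary C8a is formed suprafacially on the alkene face syn to the carbinol bridge, so its configuration is dictated by the bridgehead configuration fixed in step 3; C4a emerges cis to the new bond and is reset later, and C7 forms as an inconsequential mixture. The step needs the vinyl group syn to the ring alkene (secured in step 5) and an enolate that reacts before proton exchange scrambles its position (secured by aprotic conditions, the near‑exact charge of KH and low‑temperature trapping).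

Step 7
Reactants: 13 (4aS,8aR)‑3‑(2‑hydroxypropan‑2‑yl)‑4a,5‑dimethyl‑3,4,4a,7,8,8a‑hexahydronaphthalen‑2(1H)‑one
Product: 15 (4aS,8aR)‑4a,5‑dimethyl‑3‑(propan‑2‑ylidene)‑3,4,4a,7,8,8a‑hexahydronaphthalen‑2(1H)‑one, via tertiary methanesulfonate 14 (not isolated)
Conditions: MsCl, Et3N, CH2Cl2, 0 °C; then DBU, 0 °C → rt
Reagents that add atoms: none
Why: Sulfene mesylation of the tertiary aldol hydroxyl followed by base‑mediated elimination (aldol dehydration, E1cB‑type) and DBU equilibration of any isopropenyl isomer gives the favoured conjugated tetrasubstituted enone and removes the C7 stereocentre.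

Step 8
Reactants: 15 (4aS,8aR)‑4a,5‑dimethyl‑3‑(propan‑2‑ylidene)‑3,4,4a,7,8,8a‑hexahydronaphthalen‑2(1H)‑one
Product: 17 (4aR)‑4a,5‑dimethyl‑3‑(propan‑2‑ylidene)‑4,4a,7,8‑tetrahydronaphthalen‑2(3H)‑one, via lithium dienolate 16 (not isolated)
Conditions: LiN(iPr)2, THF, −78 °C; then PhS(Cl)=N‑t‑Bu, −78 °C
Reagents that add atoms: none
Why: Kinetic deprotonation can only occur at the C5 methylene, and sulfinimidoyl‑chloride dehydrogenation of the lithium enolate (Mukaiyama dehydrogenation, syn elimination of the sulfenamide) introduces the C4a=C5 double bond, deliberately erasing the cis ring‑fusion centre so that C8a is the only stereocentre left.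

Step 9
Reactants: 17 (4aR)‑4a,5‑dimethyl‑3‑(propan‑2‑ylidene)‑4,4a,7,8‑tetrahydronaphthalen‑2(3H)‑one
Product: 18 (2R,4aR)‑4a,5‑dimethyl‑3‑(propan‑2‑ylidene)‑2,3,4,4a,7,8‑hexahydronaphthalen‑2‑ol
Conditions: NaBH4, CeCl3·7H2O, MeOH, −78 → 0 °C
Reagents that add atoms: none
Why: Luche 1,2‑reduction of the cross‑conjugated dienone, with hydride expected to add axially from the α face as in steroidal 4‑en‑3‑ones, should give the pseudo‑equatorial 6β‑alcohol; this centre only steers step 11 and is destroyed in step 18.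

Step 10
Reactants: 18 (2R,4aR)‑4a,5‑dimethyl‑3‑(propan‑2‑ylidene)‑2,3,4,4a,7,8‑hexahydronaphthalen‑2‑ol
Product: 19 tert‑butyl{[(2R,4aR)‑4a,5‑dimethyl‑3‑(propan‑2‑ylidene)‑2,3,4,4a,7,8‑hexahydronaphthalen‑2‑yl]oxy}dimethylsilane
Conditions: TBSCl, imidazole, DMF, rt
Reagents that add atoms: tert‑butyldimethylsilyl chloride, CC(C)(C)[Si](C)(C)Cl
Why: Standard silylation of the only hydroxyl; the bulky silyl ether later shields the neighbouring C5 hydroxyl and keeps C6 at the alcohol level until the end.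

Step 11
Reactants: 19 tert‑butyl{[(2R,4aR)‑4a,5‑dimethyl‑3‑(propan‑2‑ylidene)‑2,3,4,4a,7,8‑hexahydronaphthalen‑2‑yl]oxy}dimethylsilane
Product: 21 (1R,2R,4aR,5S,6S,8aR)‑6‑[(tert‑butyldimethylsilyl)oxy]‑1,8a‑dimethyl‑7‑(propan‑2‑ylidene)decahydronaphthalene‑2,5‑diol (target locants), via bis‑thexylboryl adduct 20 (not isolated)
Conditions: thexylborane (from BH3·THF + 2,3‑dimethylbut‑2‑ene, 0 °C), THF, 0 °C → rt; then NaOH, H2O2, 0 °C → rt
Reagents that add atoms: hydrogen peroxide, OO
Why: Hydroboration–oxidation with syn addition of H and B: boron goes to the less substituted carbons C2 and C5, both additions occur on the α face anti to the axial C8a methyl (and anti to the 6β‑silyloxy group, as for 2‑cyclohexenyl ethers and steroidal 4‑en‑3β‑ols), so C1–H, C2–OH, C4a–H and C5–OH are all set from C8a and the ring fusion becomes trans, while thexylborane, itself the adduct of a tetrasubstituted alkene that does not add a second one, should spare the isopropylidene.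

Step 12
Reactants: 22 angelic acid [(2Z)‑2‑methylbut‑2‑enoic acid]; 23 2‑bromoethanol
Product: 24 2‑hydroxyethyl (2Z)‑2‑methylbut‑2‑enoate
Conditions: K2CO3, DMF, rt → 40 °C
Reagents that add atoms: none
Why: SN2 O‑alkylation of the carboxylate forms the ester without activating the acyl group, so the Z (angelate) geometry cannot isomerise to the tiglate.

Step 13
Reactants: 24 2‑hydroxyethyl (2Z)‑2‑methylbut‑2‑enoate
Product: 25 2‑oxoethyl (2Z)‑2‑methylbut‑2‑enoate
Conditions: Dess–Martin periodinane, CH2Cl2, 0 °C → rt; used crude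
Reagents that add atoms: none
Why: Dess–Martin oxidation of the primary alcohol under neutral conditions gives the sensitive α‑acyloxy aldehyde, which is used directly.

Step 14
Reactants: 26 ethyl 2‑[bis(2,2,2‑trifluoroethoxy)phosphoryl]propanoate
Product: 27 2‑[bis(2,2,2‑trifluoroethoxy)phosphoryl]propanoic acid
Conditions: LiOH·H2O (1.05 equiv), THF/H2O, 0 °C; then 1 M HCl
Reagents that add atoms: lithium hydroxide, [Li+].[OH-]
Why: Saponification of the carboxylic ethyl ester with one equivalent of hydroxide at 0 °C frees the acid, the short contact time protecting the trifluoroethyl phosphonate esters.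

Step 15
Reactants: 21 (1R,2R,4aR,5S,6S,8aR)‑6‑[(tert‑butyldimethylsilyl)oxy]‑1,8a‑dimethyl‑7‑(propan‑2‑ylidene)decahydronaphthalene‑2,5‑diol; 27 2‑[bis(2,2,2‑trifluoroethoxy)phosphoryl]propanoic acid
Product: 28 (1R,2R,4aR,5S,6S,8aR)‑6‑[(tert‑butyldimethylsilyl)oxy]‑5‑hydroxy‑1,8a‑dimethyl‑7‑(propan‑2‑ylidene)decahydronaphthalen‑2‑yl 2‑[bis(2,2,2‑trifluoroethoxy)phosphoryl]propanoate (epimers at the phosphonate α‑carbon)
Conditions: DCC, DMAP (cat.), CH2Cl2, −20 → 0 °C
Reagents that add atoms: none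
Why: Steglich esterification; the equatorial C2 hydroxyl should be acylated in preference to the C5 hydroxyl, which is flanked by the silyloxy‑bearing C6 and the ring fusion, and the phosphonate acid carries no alkene geometry that could be lost.

Step 16
Reactants: 28 phosphonate ester (as in step 15); 25 2‑oxoethyl (2Z)‑2‑methylbut‑2‑enoate
Product: 29 (1R,2R,4aR,5S,6S,8aR)‑6‑[(tert‑butyldimethylsilyl)oxy]‑5‑hydroxy‑1,8a‑dimethyl‑7‑(propan‑2‑ylidene)decahydronaphthalen‑2‑yl (2Z)‑2‑methyl‑4‑{[(2Z)‑2‑methylbut‑2‑enoyl]oxy}but‑2‑enoate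
Conditions: KN(SiMe3)2 (KHMDS, 1.05 equiv), 18‑crown‑6, THF, −78 °C; then 25
Reagents that add atoms: none
Why: Still–Gennari olefination: the bis(trifluoroethyl) phosphonate anion adds to the aldehyde and the oxaphosphetane collapses under kinetic control to the Z‑trisubstituted enoate, building the inner Z double bond on the substrate and avoiding activation of an isomerisable Z‑acid.

Step 17
Reactants: 29 silyl‑protected diester (as in step 16)
Product: 30 (1R,2R,4aR,5S,6S,8aR)‑5,6‑dihydroxy‑1,8a‑dimethyl‑7‑(propan‑2‑ylidene)decahydronaphthalen‑2‑yl (2Z)‑2‑methyl‑4‑{[(2Z)‑2‑methylbut‑2‑enoyl]oxy}but‑2‑enoate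
Conditions: HF·pyridine, pyridine, THF, 0 °C → rt
Reagents that add atoms: none
Why: Fluoride‑mediated desilylation with buffered HF·pyridine should leave both esters and both Z‑alkenes intact.

Step 18
Reactants: 30 diol diester (as in step 17)
Product: 31 (1R,2R,4aR,5S,8aR)‑5‑hydroxy‑1,8a‑dimethyl‑6‑oxo‑7‑(propan‑2‑ylidene)decahydronaphthalen‑2‑yl (2Z)‑2‑methyl‑4‑{[(2Z)‑2‑methylbut‑2‑enoyl]oxy}but‑2‑enoate (CNP0308665.1)
Conditions: MnO2 (activated, excess), CH2Cl2, rt
Reagents that add atoms: none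
Why: MnO2 allylic oxidation is chemoselective for the C6 hydroxyl, the only one allylic (to the isopropylidene), so the saturated C5 hydroxyl stays free and the base‑sensitive α‑ketol is formed last under neutral conditions.

**Compound list**

1 | 2‑methylcyclohex‑2‑en‑1‑one | CC1=CCCCC1=O | starting material
2 | 6‑methylcyclohexa‑1,5‑dien‑1‑yl trifluoromethanesulfonate | CC1=CCCC=C1OS(=O)(=O)C(F)(F)F | intermediate
3 | 2,3‑dimethylcyclohexa‑1,3‑diene | CC1=CCCC=C1C | intermediate
4 | acrolein (prop‑2‑enal) | C=CC=O | starting material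
5 | (1S,2R,4R)‑5,6‑dimethylbicyclo[2.2.2]oct‑5‑ene‑2‑carbaldehyde | O=C[C@@H]1C[C@H]2CC[C@@H]1C(C)=C2C | intermediate
6 | (1R,4R)‑5,6‑dimethylbicyclo[2.2.2]oct‑5‑en‑2‑one | O=C1C[C@H]2CC[C@@H]1C(C)=C2C | intermediate
7 | vinylmagnesium bromide | C=C[Mg]Br | starting material
8 | (1R,2R,4R)‑2‑ethenyl‑5,6‑dimethylbicyclo[2.2.2]oct‑5‑en‑2‑ol | C=C[C@]1(O)C[C@H]2CC[C@@H]1C(C)=C2C | intermediate
9 | acetone | CC(C)=O | starting material
10 | potassium (1R,2R,4R)‑2‑ethenyl‑5,6‑dimethylbicyclo[2.2.2]oct‑5‑en‑2‑olate (not isolated) | C=C[C@]1([O-])C[C@H]2CC[C@@H]1C(C)=C2C.[K+] | intermediate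
11 | potassium (4aS,8aR)‑4a,5‑dimethyl‑1,4,4a,7,8,8a‑hexahydronaphthalen‑2‑olate (not isolated) | C=1CC[C@@H]2CC([O-])=CC[C@]2(C)C=1C.[K+] | intermediate
12 | chloro{[(4aS,8aR)‑4a,5‑dimethyl‑1,4,4a,7,8,8a‑hexahydronaphthalen‑2‑yl]oxy}zinc (not isolated) | C=1CC[C@@H]2CC(O[Zn]Cl)=CC[C@]2(C)C=1C | intermediate
13 | (4aS,8aR)‑3‑(2‑hydroxypropan‑2‑yl)‑4a,5‑dimethyl‑3,4,4a,7,8,8a‑hexahydronaphthalen‑2(1H)‑one (C3 epimers) | C=1CC[C@@H]2CC(=O)C(C(C)(C)O)C[C@]2(C)C=1C | intermediate
14 | 2‑[(4aS,8aR)‑4a,5‑dimethyl‑2‑oxo‑1,2,3,4,4a,7,8,8a‑octahydronaphthalen‑3‑yl]propan‑2‑yl methanesulfonate (not isolated) | C=1CC[C@@H]2CC(=O)C(C(C)(C)OS(C)(=O)=O)C[C@]2(C)C=1C | intermediate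
15 | (4aS,8aR)‑4a,5‑dimethyl‑3‑(propan‑2‑ylidene)‑3,4,4a,7,8,8a‑hexahydronaphthalen‑2(1H)‑one | C=1CC[C@@H]2CC(=O)C(=C(C)C)C[C@]2(C)C=1C | intermediate
16 | lithium (4aS,8aR)‑4a,5‑dimethyl‑3‑(propan‑2‑ylidene)‑3,4,4a,7,8,8a‑hexahydronaphthalen‑2‑olate (not isolated) | C=1CC[C@@H]2C=C([O-])C(=C(C)C)C[C@]2(C)C=1C.[Li+] | intermediate
17 | (4aR)‑4a,5‑dimethyl‑3‑(propan‑2‑ylidene)‑4,4a,7,8‑tetrahydronaphthalen‑2(3H)‑one | C=1CCC2=CC(=O)C(=C(C)C)C[C@]2(C)C=1C | intermediate
18 | (2R,4aR)‑4a,5‑dimethyl‑3‑(propan‑2‑ylidene)‑2,3,4,4a,7,8‑hexahydronaphthalen‑2‑ol | C=1CCC2=C[C@@H](O)C(=C(C)C)C[C@]2(C)C=1C | intermediate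
19 | tert‑butyl{[(2R,4aR)‑4a,5‑dimethyl‑3‑(propan‑2‑ylidene)‑2,3,4,4a,7,8‑hexahydronaphthalen‑2‑yl]oxy}dimethylsilane | C=1CCC2=C[C@@H](O[Si](C)(C)C(C)(C)C)C(=C(C)C)C[C@]2(C)C=1C | intermediate
20 | bis‑thexylboryl adduct: 21 with (2,3‑dimethylbutan‑2‑yl)boryl groups in place of the C2 and C5 hydroxyls, drawn as monomer (not isolated) | CC(C)C(C)(C)B[C@@H]1CC[C@H]2[C@H](BC(C)(C)C(C)C)[C@@H](O[Si](C)(C)C(C)(C)C)C(=C(C)C)C[C@]2(C)[C@H]1C | intermediate
21 | (1R,2R,4aR,5S,6S,8aR)‑6‑[(tert‑butyldimethylsilyl)oxy]‑1,8a‑dimethyl‑7‑(propan‑2‑ylidene)decahydronaphthalene‑2,5‑diol | O[C@@H]1CC[C@H]2[C@H](O)[C@@H](O[Si](C)(C)C(C)(C)C)C(=C(C)C)C[C@]2(C)[C@H]1C | intermediate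
22 | angelic acid [(2Z)‑2‑methylbut‑2‑enoic acid] | C/C=C(/C)C(=O)O | starting material
23 | 2‑bromoethanol | OCCBr | starting material
24 | 2‑hydroxyethyl (2Z)‑2‑methylbut‑2‑enoate | C/C=C(/C)C(=O)OCCO | intermediate
25 | 2‑oxoethyl (2Z)‑2‑methylbut‑2‑enoate | C/C=C(/C)C(=O)OCC=O | intermediate
26 | ethyl 2‑[bis(2,2,2‑trifluoroethoxy)phosphoryl]propanoate | CCOC(=O)C(C)P(=O)(OCC(F)(F)F)OCC(F)(F)F | starting material
27 | 2‑[bis(2,2,2‑trifluoroethoxy)phosphoryl]propanoic acid | OC(=O)C(C)P(=O)(OCC(F)(F)F)OCC(F)(F)F | intermediate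
28 | (1R,2R,4aR,5S,6S,8aR)‑6‑[(tert‑butyldimethylsilyl)oxy]‑5‑hydroxy‑1,8a‑dimethyl‑7‑(propan‑2‑ylidene)decahydronaphthalen‑2‑yl 2‑[bis(2,2,2‑trifluoroethoxy)phosphoryl]propanoate | CC(C(=O)O[C@@H]1CC[C@H]2[C@H](O)[C@@H](O[Si](C)(C)C(C)(C)C)C(=C(C)C)C[C@]2(C)[C@H]1C)P(=O)(OCC(F)(F)F)OCC(F)(F)F | intermediate
29 | (1R,2R,4aR,5S,6S,8aR)‑6‑[(tert‑butyldimethylsilyl)oxy]‑5‑hydroxy‑1,8a‑dimethyl‑7‑(propan‑2‑ylidene)decahydronaphthalen‑2‑yl (2Z)‑2‑methyl‑4‑{[(2Z)‑2‑methylbut‑2‑enoyl]oxy}but‑2‑enoate | C/C=C(/C)C(=O)OC/C=C(/C)C(=O)O[C@@H]1CC[C@H]2[C@H](O)[C@@H](O[Si](C)(C)C(C)(C)C)C(=C(C)C)C[C@]2(C)[C@H]1C | intermediate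
30 | (1R,2R,4aR,5S,6S,8aR)‑5,6‑dihydroxy‑1,8a‑dimethyl‑7‑(propan‑2‑ylidene)decahydronaphthalen‑2‑yl (2Z)‑2‑methyl‑4‑{[(2Z)‑2‑methylbut‑2‑enoyl]oxy}but‑2‑enoate | C/C=C(/C)C(=O)OC/C=C(/C)C(=O)O[C@@H]1CC[C@H]2[C@H](O)[C@@H](O)C(=C(C)C)C[C@]2(C)[C@H]1C | intermediate
31 | (1R,2R,4aR,5S,8aR)‑5‑hydroxy‑1,8a‑dimethyl‑6‑oxo‑7‑(propan‑2‑ylidene)decahydronaphthalen‑2‑yl (2Z)‑2‑methyl‑4‑{[(2Z)‑2‑methylbut‑2‑enoyl]oxy}but‑2‑enoate | C/C=C(/C)C(=O)OC/C=C(/C)C(=O)O[C@@H]1CC[C@H]2[C@H](O)C(=O)C(=C(C)C)C[C@]2(C)[C@H]1C | target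

**Step count**

Total: 18 steps. Longest linear sequence: 15 steps (steps 1–11 and 15–18); steps 12–14 prepare the side‑chain reagents.

**Steps most likely to fail, with fallbacks**

Step 11. The risk is competing addition of borane to the exocyclic tetrasubstituted alkene, or incomplete addition at the hindered ring‑fusion alkene under the mild conditions needed to spare it. The fallback sets out from 18 and returns at 21, masking the isopropylidene before hydroboration. Hydroxyl‑directed epoxidation of 18 (VO(acac)2 cat., t‑BuOOH, CH2Cl2, 0 °C), expected to be fastest at the tetrasubstituted allylic C=C, should give the spiro‑epoxy alcohol F1. Silylation (TBSCl, imidazole, DMF) gives the spiro‑epoxy silyl ether F2. With no competing alkene left, excess BH3·THF followed by NaOH/H2O2 hydroxylates both ring alkenes with the same facial control to give the spiro‑epoxy diol F3. Oxygen transfer from the epoxide to PPh3 (CH3ReO3 cat., benzene, 60 °C) restores the isopropylidene and gives 21.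

Step 6. The risk is proton transfer between the enolate and acetone, or reversal of the aldol addition, which would return the simple ketone and lose the regiochemical advantage of the rearrangement. The fallback sets out from 8 and returns at 13. The rearrangement is run as before (KH, 18‑crown‑6, THF), but enolate 11 is silylated (Me3SiCl, Et3N, −78 °C) and isolated as the trimethylsilyl enol ether F4. A Mukaiyama aldol addition of F4 to acetone 9 (TiCl4, CH2Cl2, −78 °C) then gives 13.

Step 4. The risk is stalling of the copper‑mediated oxygenation or competing allylic autoxidation of the electron‑rich tetrasubstituted alkene. The fallback sets out from 5 and returns at 6. Pinnick oxidation (NaClO2, NaH2PO4, 2‑methylbut‑2‑ene, t‑BuOH/H2O) gives the carboxylic acid F5. α‑Hydroxylation of its dianion (LiN(iPr)2 2.2 equiv, THF; O2; then Na2SO3) gives the α‑hydroxy acid F6. Oxidative decarboxylation with NaIO4 (aq. MeOH) gives 6.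

Further compounds
F1 | step 11 | spiro‑epoxy alcohol: 18 with the isopropylidene C=C epoxidised on the face of the hydroxyl | C=1CCC2=C[C@@H](O)[C@@]3(OC3(C)C)C[C@]2(C)C=1C
F2 | step 11 | tert‑butyldimethylsilyl ether of F1 | C=1CCC2=C[C@@H](O[Si](C)(C)C(C)(C)C)[C@@]3(OC3(C)C)C[C@]2(C)C=1C
F3 | step 11 | spiro‑epoxy diol: F2 with both ring alkenes hydroxylated as in 21 | O[C@@H]1CC[C@H]2[C@H](O)[C@@H](O[Si](C)(C)C(C)(C)C)[C@@]3(OC3(C)C)C[C@]2(C)[C@H]1C
F4 | step 6 | trimethyl{[(4aS,8aR)‑4a,5‑dimethyl‑1,4,4a,7,8,8a‑hexahydronaphthalen‑2‑yl]oxy}silane | C=1CC[C@@H]2CC(O[Si](C)(C)C)=CC[C@]2(C)C=1C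
F5 | step 4 | (1S,2R,4R)‑5,6‑dimethylbicyclo[2.2.2]oct‑5‑ene‑2‑carboxylic acid | OC(=O)[C@@H]1C[C@H]2CC[C@@H]1C(C)=C2C
F6 | step 4 | (1R,4R)‑2‑hydroxy‑5,6‑dimethylbicyclo[2.2.2]oct‑5‑ene‑2‑carboxylic acid (both C2 epimers) | OC(=O)C1(O)C[C@H]2CC[C@@H]1C(C)=C2C
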